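Everything rests on cutting the aryl ether bond O1–C8a of ring C. The feature exploited is that the ring-C oxygen O1 is bonded on one side to the benzylic stereocentre C2 and on the other to C8a, the ring-A carbon flanked by C8 (prenyl) and C4a (bearing the C4 carbonyl). A palladium-catalysed intramolecular C–O coupling of a free (S)-C2 carbinol with a C8a triflate therefore closes ring C in one operation, fixes the 8-prenyl pattern and never touches the C2–O bond. The precursor is a 1,3-diarylpropane with the C8a triflate, MOM-protected phenols, C4 as a silyl ether (latent ketone) and the C2 hydroxyl as its only free OH, set by CBS reduction after C4–O is capped.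

Key step: step 11

Remark: C4 is only a temporary stereocentre (it is the carbonyl carbon of the target); it is formed as a racemate in step 8 and both C4 epimers are carried together, so C4 is left undefined in the SMILES of 13 to 19, while C2 is uniformly S from step 10 on.

Step 1
Reactants: 1 2,4,6-trihydroxybenzaldehyde; 2 prenyl bromide (1-bromo-3-methylbut-2-ene)
Product: 3 2,4,6-trihydroxy-3-(3-methylbut-2-en-1-yl)benzaldehyde
Conditions: DBU, THF, 0 °C to rt
Reagents that add atoms: none
Why: Base-mediated nuclear C-prenylation (Friedel–Crafts-type C-alkylation of a phloroglucinol phenoxide by an allylic bromide); the two open ring carbons of 1 are equivalent, so mono-alkylation can give only one constitutional isomer.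

Step 2
Reactants: 3 2,4,6-trihydroxy-3-(3-methylbut-2-en-1-yl)benzaldehyde
Product: 4 2-hydroxy-4,6-bis(methoxymethoxy)-3-(3-methylbut-2-en-1-yl)benzaldehyde
Conditions: MOMCl (2.1 equiv), iPr2NEt, CH2Cl2, 0 °C
Reagents that add atoms: chloromethyl methyl ether (MOMCl), COCCl
Why: Williamson-type O-alkylation with a chloromethyl ether; the unchelated 4-OH should react first and the second MOM group should go to the less hindered chelated hydroxyl remote from the prenyl group, which leaves free the hydroxyl flanked by prenyl and formyl, on the carbon that becomes C8a.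

Step 3
Reactants: 4 2-hydroxy-4,6-bis(methoxymethoxy)-3-(3-methylbut-2-en-1-yl)benzaldehyde
Product: 5 2-formyl-3,5-bis(methoxymethoxy)-6-(3-methylbut-2-en-1-yl)phenyl trifluoromethanesulfonate (ring-A aldehyde)
Conditions: Tf2O, pyridine, CH2Cl2, −10 °C to rt
Reagents that add atoms: trifluoromethanesulfonic anhydride (Tf2O), O=S(=O)(OS(=O)(=O)C(F)(F)F)C(F)(F)F
Why: O-sulfonylation of the only free phenol (aryl triflate formation), which marks the carbon between the prenyl group and the formyl-bearing carbon as the later C8a electrophile.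

Step 4
Reactants: 6 2,4-dihydroxyacetophenone; 2 prenyl bromide
Product: 7 2-hydroxy-4-[(3-methylbut-2-en-1-yl)oxy]acetophenone
Conditions: K2CO3, acetone, reflux
Reagents that add atoms: none
Why: Williamson ether synthesis; the 4-OH should be alkylated selectively because the 2-OH is tied up in the hydrogen bond to the acetyl group.

Step 5
Reactants: 7 2-hydroxy-4-[(3-methylbut-2-en-1-yl)oxy]acetophenone
Product: 8 2-methoxy-4-[(3-methylbut-2-en-1-yl)oxy]acetophenone
Conditions: MeI, K2CO3, DMF, 40 °C
Reagents that add atoms: iodomethane (MeI), CI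
Why: Williamson O-methylation of the chelated phenol under more forcing conditions, which also removes the hydrogen bond that would otherwise steer the following rearrangement to C3.

Step 6
Reactants: 8 2-methoxy-4-[(3-methylbut-2-en-1-yl)oxy]acetophenone
Product: 10 1-[4-hydroxy-2-methoxy-5-(2-methylbut-3-en-2-yl)phenyl]ethan-1-one, via ortho-dienone 9 (not isolated)
Conditions: EtOH/H2O 4:1, 130–140 °C, sealed tube
Reagents that add atoms: none
Why: Aromatic Claisen rearrangement ([3,3]-sigmatropic shift with allyl inversion) should deliver the 1,1-dimethylallyl group to the open ortho carbon C5 in preference to C3, which is wedged between two oxygen substituents, after which the dienone tautomerises to the phenol.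

Step 7
Reactants: 10 1-[4-hydroxy-2-methoxy-5-(2-methylbut-3-en-2-yl)phenyl]ethan-1-one
Product: 11 1-[2-methoxy-4-(methoxymethoxy)-5-(2-methylbut-3-en-2-yl)phenyl]ethan-1-one (ring-B ketone)
Conditions: MOMCl, K2CO3, acetone, 50 °C
Reagents that add atoms: chloromethyl methyl ether (MOMCl), COCCl
Why: Williamson-type MOM protection of the acidic para-acyl phenol, the only hydroxyl present.

Step 8
Reactants: 11 ring-B ketone; 5 ring-A aldehyde
Product: 14 racemic aldol adduct 2-{1-hydroxy-3-[2-methoxy-4-(methoxymethoxy)-5-(2-methylbut-3-en-2-yl)phenyl]-3-oxopropyl}-3,5-bis(methoxymethoxy)-6-(3-methylbut-2-en-1-yl)phenyl trifluoromethanesulfonate, via lithium enolate 12 (not isolated), via lithium aldolate 13 (not isolated)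
Conditions: LiN(iPr)2 (1.0 equiv), THF, −78 °C; then 5, −78 °C; AcOH quench at −78 °C
Reagents that add atoms: none
Why: Directed (crossed) aldol addition of the kinetic lithium enolate of a methyl ketone to a non-enolisable aldehyde at low temperature; the C4 carbinol forms as a racemate, which is of no consequence because C4 becomes the carbonyl carbon in step 13.

Step 9
Reactants: 14 racemic aldol adduct
Product: 15 racemic β-silyloxy ketone (C4 tert-butyldimethylsilyl ether of 14)
Conditions: TBSOTf, 2,6-lutidine, CH2Cl2, −78 °C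
Reagents that add atoms: tert-butyldimethylsilyl trifluoromethanesulfonate (TBSOTf), CC(C)(C)[Si](C)(C)OS(=O)(=O)C(F)(F)F
Why: Silyl ether formation with a silyl triflate and a hindered pyridine base on the only hydroxyl present, so that the C4 oxygen is capped before the C2 hydroxyl exists and two similar carbinols never have to be told apart.

Step 10
Reactants: 15 racemic β-silyloxy ketone
Product: 17 (3S)-carbinol triflate 2-{(3S)-1-[(tert-butyldimethylsilyl)oxy]-3-hydroxy-3-[2-methoxy-4-(methoxymethoxy)-5-(2-methylbut-3-en-2-yl)phenyl]propyl}-3,5-bis(methoxymethoxy)-6-(3-methylbut-2-en-1-yl)phenyl trifluoromethanesulfonate (both C1 epimers), via catechol borate ester 16 (not isolated)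
Conditions: (R)-2-methyl-CBS-oxazaborolidine (20 mol%), catecholborane, toluene, −78 to −40 °C; then aqueous work-up
Reagents that add atoms: none
Why: Corey–Bakshi–Shibata reduction, in which the (R)-oxazaborolidine should treat the aryl group as the large substituent and deliver hydride to the Re face of the ketone, setting C2 as S under catalyst control irrespective of the remote C4 centre, while catecholborane at low temperature leaves the alkenes untouched.

Step 11
Reactants: 17 (3S)-carbinol triflate (both C4 epimers in flavan numbering)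
Product: 18 (2S)-4-[(tert-butyldimethylsilyl)oxy]-5,7-bis(methoxymethoxy)-2-[2-methoxy-4-(methoxymethoxy)-5-(2-methylbut-3-en-2-yl)phenyl]-8-(3-methylbut-2-en-1-yl)chromane (both C4 epimers)
Conditions: Pd(OAc)2 (5 mol%), 2-(di-tert-butylphosphino)-1,1'-binaphthyl (7.5 mol%), Cs2CO3 (1.5 equiv), toluene, 80 °C
Reagents that add atoms: none
Why: Zerovalent palladium, generated from Pd(OAc)2 and the bulky di-tert-butylphosphine, should insert into the C8a–OTf bond, Cs2CO3 should then turn the coordinated C2 hydroxyl into an alkoxide to give a seven-membered aryl(alkoxo)palladacycle, and C–O reductive elimination should release the flavan and the catalyst. The closest known reaction type is the Buchwald–Hartwig-type intramolecular etherification of aryl halides and sulfonates with secondary alcohols, which converts enantioenriched carbinols into chromans. Ring C, a six-membered dihydropyran, closes in the 6-exo sense by attack of the tethered oxygen on the palladium-bound sp2 carbon C8a. No stereocentre is created: the C2–O bond is never broken, so the S configuration from step 10 is carried over, and both C4 epimers should cyclise. The step needs C–O reductive elimination to win over β-hydride elimination, S–O cleavage of the triflate and silyl migration; the bulky electron-rich ligand, the weak insoluble carbonate base in toluene, and the fact that C2–OH is the only free hydroxyl (the silylated C4 oxygen could in any case reach C8a only through a four-membered ring) should secure this. Regiochemistry is fixed beforehand, because the triflate sits on the carbon between the prenyl group and C4a.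

Step 12
Reactants: 18 (2S)-flavan C4 silyl ether
Product: 19 (2S)-5,7-bis(methoxymethoxy)-2-[2-methoxy-4-(methoxymethoxy)-5-(2-methylbut-3-en-2-yl)phenyl]-8-(3-methylbut-2-en-1-yl)chroman-4-ol (both C4 epimers)
Conditions: Bu4NF, THF, 0 °C to rt
Reagents that add atoms: none
Why: Fluoride-induced desilylation driven by Si–F bond formation; MOM ethers, alkenes and the new aryl ether are inert to fluoride.

Step 13
Reactants: 19 (2S)-flavan-4-ol
Product: 20 (2S)-5,7-bis(methoxymethoxy)-2-[2-methoxy-4-(methoxymethoxy)-5-(2-methylbut-3-en-2-yl)phenyl]-8-(3-methylbut-2-en-1-yl)chroman-4-one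
Conditions: Dess–Martin periodinane, NaHCO3, CH2Cl2, 0 °C to rt
Reagents that add atoms: none
Why: Dess–Martin oxidation of the benzylic secondary alcohol under buffered conditions should merge both C4 epimers into one ketone and avoids the base that could open the chromanone ring and endanger C2.

Step 14
Reactants: 20 tris-MOM flavanone
Product: 21 (2S)-5,7-dihydroxy-2-[4-hydroxy-2-methoxy-5-(2-methylbut-3-en-2-yl)phenyl]-8-(3-methylbut-2-en-1-yl)chroman-4-one (CNP0308136.1)
Conditions: 3 M HCl (aq), MeOH, 40 °C
Reagents that add atoms: none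
Why: Acid-catalysed transacetalisation of the three aryl MOM ethers in methanol, under conditions mild enough to spare the two prenyl-type alkenes and not to racemise C2.

Compound list

1 | 2,4,6-trihydroxybenzaldehyde | O=Cc1c(O)cc(O)cc1O | starting material
2 | prenyl bromide (1-bromo-3-methylbut-2-ene) | CC(C)=CCBr | starting material
3 | 2,4,6-trihydroxy-3-(3-methylbut-2-en-1-yl)benzaldehyde | O=Cc1c(O)cc(O)c(CC=C(C)C)c1O | intermediate
4 | 2-hydroxy-4,6-bis(methoxymethoxy)-3-(3-methylbut-2-en-1-yl)benzaldehyde | O=Cc1c(OCOC)cc(OCOC)c(CC=C(C)C)c1O | intermediate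
5 | 2-formyl-3,5-bis(methoxymethoxy)-6-(3-methylbut-2-en-1-yl)phenyl trifluoromethanesulfonate | O=Cc1c(OCOC)cc(OCOC)c(CC=C(C)C)c1OS(=O)(=O)C(F)(F)F | intermediate
6 | 2,4-dihydroxyacetophenone | CC(=O)c1ccc(O)cc1O | starting material
7 | 2-hydroxy-4-[(3-methylbut-2-en-1-yl)oxy]acetophenone | CC(=O)c1ccc(OCC=C(C)C)cc1O | intermediate
8 | 2-methoxy-4-[(3-methylbut-2-en-1-yl)oxy]acetophenone | CC(=O)c1ccc(OCC=C(C)C)cc1OC | intermediate
9 | 4-acetyl-3-methoxy-6-(2-methylbut-3-en-2-yl)cyclohexa-2,4-dien-1-one (ortho-dienone, racemic) | CC(=O)C1=CC(C(C)(C)C=C)C(=O)C=C1OC | intermediate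
10 | 1-[4-hydroxy-2-methoxy-5-(2-methylbut-3-en-2-yl)phenyl]ethan-1-one | CC(=O)c1cc(C(C)(C)C=C)c(O)cc1OC | intermediate
11 | 1-[2-methoxy-4-(methoxymethoxy)-5-(2-methylbut-3-en-2-yl)phenyl]ethan-1-one | CC(=O)c1cc(C(C)(C)C=C)c(OCOC)cc1OC | intermediate
12 | lithium 1-[2-methoxy-4-(methoxymethoxy)-5-(2-methylbut-3-en-2-yl)phenyl]ethen-1-olate (lithium enolate of 11) | [Li]OC(=C)c1cc(C(C)(C)C=C)c(OCOC)cc1OC | intermediate
13 | lithium aldolate of 14 (racemic) | C=CC(C)(C)c1cc(C(=O)CC(O[Li])c2c(OCOC)cc(OCOC)c(CC=C(C)C)c2OS(=O)(=O)C(F)(F)F)c(OC)cc1OCOC | intermediate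
14 | 2-{1-hydroxy-3-[2-methoxy-4-(methoxymethoxy)-5-(2-methylbut-3-en-2-yl)phenyl]-3-oxopropyl}-3,5-bis(methoxymethoxy)-6-(3-methylbut-2-en-1-yl)phenyl trifluoromethanesulfonate (racemic) | C=CC(C)(C)c1cc(C(=O)CC(O)c2c(OCOC)cc(OCOC)c(CC=C(C)C)c2OS(=O)(=O)C(F)(F)F)c(OC)cc1OCOC | intermediate
15 | 2-{1-[(tert-butyldimethylsilyl)oxy]-3-[2-methoxy-4-(methoxymethoxy)-5-(2-methylbut-3-en-2-yl)phenyl]-3-oxopropyl}-3,5-bis(methoxymethoxy)-6-(3-methylbut-2-en-1-yl)phenyl trifluoromethanesulfonate (racemic) | C=CC(C)(C)c1cc(C(=O)CC(O[Si](C)(C)C(C)(C)C)c2c(OCOC)cc(OCOC)c(CC=C(C)C)c2OS(=O)(=O)C(F)(F)F)c(OC)cc1OCOC | intermediate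
16 | catechol borate ester of 17 (O-(1,3,2-benzodioxaborol-2-yl) derivative, S at the carbinol carbon, both C4 epimers) | C=CC(C)(C)c1cc([C@@H](OB2Oc3ccccc3O2)CC(O[Si](C)(C)C(C)(C)C)c2c(OCOC)cc(OCOC)c(CC=C(C)C)c2OS(=O)(=O)C(F)(F)F)c(OC)cc1OCOC | intermediate
17 | 2-{(3S)-1-[(tert-butyldimethylsilyl)oxy]-3-hydroxy-3-[2-methoxy-4-(methoxymethoxy)-5-(2-methylbut-3-en-2-yl)phenyl]propyl}-3,5-bis(methoxymethoxy)-6-(3-methylbut-2-en-1-yl)phenyl trifluoromethanesulfonate (both C1 epimers; key-step precursor) | C=CC(C)(C)c1cc([C@@H](O)CC(O[Si](C)(C)C(C)(C)C)c2c(OCOC)cc(OCOC)c(CC=C(C)C)c2OS(=O)(=O)C(F)(F)F)c(OC)cc1OCOC | intermediate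
18 | (2S)-4-[(tert-butyldimethylsilyl)oxy]-5,7-bis(methoxymethoxy)-2-[2-methoxy-4-(methoxymethoxy)-5-(2-methylbut-3-en-2-yl)phenyl]-8-(3-methylbut-2-en-1-yl)chromane (both C4 epimers; key-step product) | C=CC(C)(C)c1cc([C@@H]2CC(O[Si](C)(C)C(C)(C)C)c3c(OCOC)cc(OCOC)c(CC=C(C)C)c3O2)c(OC)cc1OCOC | intermediate
19 | (2S)-5,7-bis(methoxymethoxy)-2-[2-methoxy-4-(methoxymethoxy)-5-(2-methylbut-3-en-2-yl)phenyl]-8-(3-methylbut-2-en-1-yl)chroman-4-ol (both C4 epimers) | C=CC(C)(C)c1cc([C@@H]2CC(O)c3c(OCOC)cc(OCOC)c(CC=C(C)C)c3O2)c(OC)cc1OCOC | intermediate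
20 | (2S)-5,7-bis(methoxymethoxy)-2-[2-methoxy-4-(methoxymethoxy)-5-(2-methylbut-3-en-2-yl)phenyl]-8-(3-methylbut-2-en-1-yl)chroman-4-one | C=CC(C)(C)c1cc([C@@H]2CC(=O)c3c(OCOC)cc(OCOC)c(CC=C(C)C)c3O2)c(OC)cc1OCOC | intermediate
21 | (2S)-5,7-dihydroxy-2-[4-hydroxy-2-methoxy-5-(2-methylbut-3-en-2-yl)phenyl]-8-(3-methylbut-2-en-1-yl)chroman-4-one (CNP0308136.1) | C=CC(C)(C)c1cc([C@@H]2CC(=O)c3c(O)cc(O)c(CC=C(C)C)c3O2)c(OC)cc1O | target

Total step count: 14. Longest linear sequence: 11 steps (steps 4 to 14, from 6).

Steps most likely to fail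

Step 11. What may go wrong: sluggish oxidative addition into the doubly ortho-substituted, electron-rich triflate; β-hydride elimination from the palladium alkoxide, which oxidises the C2 carbinol and reduces the arene; base-induced loss of the triflyl group; or silyl migration from the C4 oxygen to the C2 oxygen. The fallback sets out from 15 and comes back at 18. Reduction of 15 with the enantiomeric (S)-2-methyl-CBS-oxazaborolidine and catecholborane should give the (3R)-carbinol triflate F1. Et4NOH in dioxane at rt should then cleave the aryl triflate to the (3R)-carbinol phenol F2. An intramolecular Mitsunobu etherification (PPh3, DIAD, THF, 0 °C) should close ring C by SN2 displacement at C2 with inversion, which gives 18 with the 2S configuration.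

Step 6. What may go wrong: migration to C3 instead of C5, thermal loss of the prenyl group, or further rearrangement and cyclisation of the ortho-(1,1-dimethylallyl)phenol at the temperature needed. The fallback sets out from 6 and comes back at 11. MOMCl with K2CO3 in acetone should protect the unchelated 4-OH to give 2-hydroxy-4-(methoxymethoxy)acetophenone F3. MeI with K2CO3 in DMF should give 2-methoxy-4-(methoxymethoxy)acetophenone F4. NBS in MeCN at 0 °C should brominate C5 (para to the methoxy group, ortho to the MOM ether) to give 5-bromo-2-methoxy-4-(methoxymethoxy)acetophenone F5. A branched-selective (γ-selective) Suzuki–Miyaura coupling with 3-methylbut-2-enylboronic acid pinacol ester (Pd(OAc)2, a biaryl dialkylphosphine ligand, K3PO4, THF/H2O) should then install the 1,1-dimethylallyl group and give 11.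

Step 2. What may go wrong: incomplete discrimination between the two chelated hydroxyls, so that a MOM group also ends up on the oxygen next to the prenyl group. The fallback sets out from 1 and comes back at 5, replacing steps 1 to 3 by a sequence in which the regiochemistry is set by a sigmatropic shift. MOMCl (1 equiv) with iPr2NEt should give 2,6-dihydroxy-4-(methoxymethoxy)benzaldehyde F6. Compound 2 with K2CO3 in acetone should etherify one of the two equivalent hydroxyls to give 2-hydroxy-4-(methoxymethoxy)-6-[(3-methylbut-2-en-1-yl)oxy]benzaldehyde F7. Tf2O with pyridine should give 2-formyl-5-(methoxymethoxy)-3-[(3-methylbut-2-en-1-yl)oxy]phenyl trifluoromethanesulfonate F8. Heating in N,N-diethylaniline at about 190 °C should trigger a para-Claisen rearrangement (Claisen then Cope shift, no net allyl inversion) that moves the prenyl group to the carbon para to the ether oxygen, between the triflate and the MOM ether, giving 2-formyl-3-hydroxy-5-(methoxymethoxy)-6-(3-methylbut-2-en-1-yl)phenyl trifluoromethanesulfonate F9. MOMCl with iPr2NEt should then cap the released phenol to give 5.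

Further compounds

F1 | step 11 | 2-{(3R)-1-[(tert-butyldimethylsilyl)oxy]-3-hydroxy-3-[2-methoxy-4-(methoxymethoxy)-5-(2-methylbut-3-en-2-yl)phenyl]propyl}-3,5-bis(methoxymethoxy)-6-(3-methylbut-2-en-1-yl)phenyl trifluoromethanesulfonate (both C1 epimers) | C=CC(C)(C)c1cc([C@H](O)CC(O[Si](C)(C)C(C)(C)C)c2c(OCOC)cc(OCOC)c(CC=C(C)C)c2OS(=O)(=O)C(F)(F)F)c(OC)cc1OCOC
F2 | step 11 | 2-{(3R)-1-[(tert-butyldimethylsilyl)oxy]-3-hydroxy-3-[2-methoxy-4-(methoxymethoxy)-5-(2-methylbut-3-en-2-yl)phenyl]propyl}-3,5-bis(methoxymethoxy)-6-(3-methylbut-2-en-1-yl)phenol (both C1 epimers) | C=CC(C)(C)c1cc([C@H](O)CC(O[Si](C)(C)C(C)(C)C)c2c(OCOC)cc(OCOC)c(CC=C(C)C)c2O)c(OC)cc1OCOC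
F3 | step 6 | 2-hydroxy-4-(methoxymethoxy)acetophenone | CC(=O)c1ccc(OCOC)cc1O
F4 | step 6 | 2-methoxy-4-(methoxymethoxy)acetophenone | CC(=O)c1ccc(OCOC)cc1OC
F5 | step 6 | 5-bromo-2-methoxy-4-(methoxymethoxy)acetophenone | CC(=O)c1cc(Br)c(OCOC)cc1OC
F6 | step 2 | 2,6-dihydroxy-4-(methoxymethoxy)benzaldehyde | O=Cc1c(O)cc(OCOC)cc1O
F7 | step 2 | 2-hydroxy-4-(methoxymethoxy)-6-[(3-methylbut-2-en-1-yl)oxy]benzaldehyde | O=Cc1c(O)cc(OCOC)cc1OCC=C(C)C
F8 | step 2 | 2-formyl-5-(methoxymethoxy)-3-[(3-methylbut-2-en-1-yl)oxy]phenyl trifluoromethanesulfonate | O=Cc1c(OCC=C(C)C)cc(OCOC)cc1OS(=O)(=O)C(F)(F)F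
F9 | step 2 | 2-formyl-3-hydroxy-5-(methoxymethoxy)-6-(3-methylbut-2-en-1-yl)phenyl trifluoromethanesulfonate | O=Cc1c(O)cc(OCOC)c(CC=C(C)C)c1OS(=O)(=O)C(F)(F)F
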